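**Retrosynthetic overview**
1. Target 14 ⇐ (E)-allylic alcohol 13 by Sharpless epoxidation: both oxirane C–O bonds and both side-chain stereocentres, last step.
2. 13 ⇐ methyl ketone 11 (olefination, ester reduction) ⇐ allylsilane 10 + enone 2 (Hosomi–Sakurai: side-chain C–C bond, C-5 stereocentre and exocyclic methylene in one step).
3. 10 ⇐ octalone 5 by cis conjugate methylation (C-4a), enol triflate → allylsilane, and ester-enolate methylation (quaternary C-1, steered by the angular methyl).
4. 5 ⇐ 1 + 2 by asymmetric reductive Michael addition, then aldol condensation.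
5. Ring order: ring A comes with 1, ring B is annulated in steps 1–2, the oxirane is closed last. Chirality is relayed C-1(H) → C-8a → C-4a → C-1(Me).

Assumption: the SMILES is read literally, i.e. a cis-fused decalin with H-8a, the angular methyl, the CO2Me group and the side chain all on one face (the ring-fusion epimer of the natural isocupressate series); 1 is bought (it is also one allylic oxidation away from methyl cyclohex-1-ene-1-carboxylate).

Locants are those of the naphthalene names: C-1 carries the ester, C-4a the angular methyl, C-5 the side chain, C-6 the methylidene, C-8a is the ring-fusion CH.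

**Route**

Step 1
Reactants: 1 methyl 3-oxocyclohex-1-ene-1-carboxylate; 2 but-3-en-2-one
Product: 4 methyl (1S,2R)-3-oxo-2-(3-oxobutyl)cyclohexane-1-carboxylate, via silyl enol ether 3 (not isolated)
Conditions: Cu(OAc)2·H2O (3 mol %), (S)-DTBM-SEGPHOS (3.3 mol %; the (R)-ligand if the ester reverses the sense known for isophorone), (EtO)2MeSiH (1.2 equiv), toluene, 0 °C; then cannulate into 2 (2 equiv), TiCl4 (1.2 equiv), CH2Cl2, −78 °C; aq. NaHCO3
Reagents that add atoms: none
Why: Proposed new method: a bisphosphine-ligated copper hydride should add hydride enantioselectively to C-1 of 1 (the carbon β to the ketone, the stronger acceptor and the site where alkylcopper reagents are known to attack such γ-keto enoates), the silane turns the copper enolate over to the regiodefined silyl enol ether 3, and TiCl4-promoted Mukaiyama–Michael addition to 2 then occurs anti to the CO2Me group to give the 1,2-trans product; the closest known reaction type is the asymmetric copper hydride 1,4-reduction of 3-alkylcyclohexenones with tandem Mukaiyama aldol or alkylation of the silyl enol ether, which has not been shown for a 3-alkoxycarbonyl enone or with an enone as the trap.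

Step 2
Reactants: 4 methyl (1S,2R)-3-oxo-2-(3-oxobutyl)cyclohexane-1-carboxylate
Product: 5 methyl (1S,8aR)-6-oxo-1,2,3,4,6,7,8,8a-octahydronaphthalene-1-carboxylate
Conditions: TsOH·H2O (10 mol %), toluene, reflux (Dean–Stark), 2 h; chromatography
Reagents that add atoms: none
Why: acid-catalysed intramolecular aldol condensation (second stage of a Robinson annulation) closes ring B; the ester does not enolise under acid so C-1 is untouched, C-8a keeps or relaxes to the trans arrangement (favoured only about 3:1), and the minor cis epimer is removed here because it would end in the enantiomeric series once C-1 is re-formed in step 5.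

Step 3
Reactants: 5 methyl (1S,8aR)-6-oxo-1,2,3,4,6,7,8,8a-octahydronaphthalene-1-carboxylate
Product: 7 methyl (1S,4aS,8aR)-4a-methyl-6-{[(trifluoromethyl)sulfonyl]oxy}-1,2,3,4,4a,7,8,8a-octahydronaphthalene-1-carboxylate, via lithium enolate 6 (not isolated)
Conditions: Me2CuLi (1.5 equiv, from MeLi and CuI), Et2O, −20 to 0 °C; then PhNTf2 (1.6 equiv), THF, 0 °C to rt
Reagents that add atoms: lithium dimethylcuprate [Li+].C[Cu-]C; N-phenylbis(trifluoromethanesulfonimide) O=S(=O)(N(c1ccccc1)S(=O)(=O)C(F)(F)F)C(F)(F)F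
Why: cuprate 1,4-addition to an 8a-H octalone is the classical route to cis-fused angular-methyl decalones, the methyl entering C-4a on the face of H-8a because the other face is screened by the axial hydrogens of ring A, and the regiodefined enolate 6 is then O-triflated by PhNTf2.

Step 4
Reactants: 7 methyl (1S,4aS,8aR)-4a-methyl-6-{[(trifluoromethyl)sulfonyl]oxy}-1,2,3,4,4a,7,8,8a-octahydronaphthalene-1-carboxylate
Product: 8 methyl (1S,4aS,8aR)-4a-methyl-6-[(trimethylsilyl)methyl]-1,2,3,4,4a,7,8,8a-octahydronaphthalene-1-carboxylate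
Conditions: Me3SiCH2MgCl (1.5 equiv), Pd(PPh3)4 (3 mol %), THF, 0 °C to rt
Reagents that add atoms: (trimethylsilyl)methylmagnesium chloride C[Si](C)(C)C[Mg]Cl
Why: Kumada coupling of an enol triflate with Me3SiCH2MgCl under zerovalent palladium catalysis is a standard allylsilane synthesis; this bulky Grignard reagent does not add to the ester at this temperature and no stereocentre is touched (C-1 is still epimerisable but is re-set in step 5).

Step 5
Reactants: 8 methyl (1S,4aS,8aR)-4a-methyl-6-[(trimethylsilyl)methyl]-1,2,3,4,4a,7,8,8a-octahydronaphthalene-1-carboxylate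
Product: 10 methyl (1S,4aR,8aS)-1,4a-dimethyl-6-[(trimethylsilyl)methyl]-1,2,3,4,4a,7,8,8a-octahydronaphthalene-1-carboxylate, via lithium ester enolate 9 (not isolated)
Conditions: LiN(iPr)2 (1.3 equiv), THF, −78 °C; then MeI (3 equiv), DMPU, −78 to −20 °C
Reagents that add atoms: iodomethane CI
Why: ester enolate alkylation in which the angular methyl sets the quaternary centre: A(1,3) strain in enolate 9 turns the C-8a–C-8 bond axial on ring A, which puts the C-4a methyl syn-axial over one face of C-1, so MeI enters from the other face and the CO2Me group ends cis to the angular methyl and to H-8a, the same outcome as in the classical C-4 methylation of resin-acid ester enolates.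

Step 6
Reactants: 10 methyl (1S,4aR,8aS)-1,4a-dimethyl-6-[(trimethylsilyl)methyl]-1,2,3,4,4a,7,8,8a-octahydronaphthalene-1-carboxylate; 2 but-3-en-2-one
Product: 11 methyl (1S,4aR,5S,8aS)-1,4a-dimethyl-6-methylidene-5-(3-oxobutyl)decahydronaphthalene-1-carboxylate
Conditions: 2 (2 equiv), TiCl4 (1.2 equiv), CH2Cl2, −78 °C; aq. NaHCO3
Reagents that add atoms: none
Why: Hosomi–Sakurai conjugate allylation: TiCl4-activated 2 attacks the γ-carbon of the allylsilane (C-5) with loss of silicon, which shifts the double bond to the exocyclic position, and it approaches from the convex face of the cis-decalin (the face of the angular methyl and H-8a; the other face is closed by ring A), so the side chain ends cis to the angular methyl (5S).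

Step 7
Reactants: 11 methyl (1S,4aR,5S,8aS)-1,4a-dimethyl-6-methylidene-5-(3-oxobutyl)decahydronaphthalene-1-carboxylate
Product: 12 methyl (1S,4aR,5S,8aS)-5-[(3E)-5-ethoxy-3-methyl-5-oxopent-3-en-1-yl]-1,4a-dimethyl-6-methylidenedecahydronaphthalene-1-carboxylate
Conditions: (iPrO)2P(O)CH2CO2Et (2 equiv), NaH (1.9 equiv), THF, 0 to 40 °C
Reagents that add atoms: ethyl 2-(diisopropoxyphosphoryl)acetate CCOC(=O)CP(=O)(OC(C)C)OC(C)C
Why: Horner–Wadsworth–Emmons olefination of the only ketone; the bulky diisopropyl phosphonate favours the (E)-trisubstituted enoate (about 9:1 expected for a methyl ketone) and the ester on the quaternary carbon is inert.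

Step 8
Reactants: 12 methyl (1S,4aR,5S,8aS)-5-[(3E)-5-ethoxy-3-methyl-5-oxopent-3-en-1-yl]-1,4a-dimethyl-6-methylidenedecahydronaphthalene-1-carboxylate
Product: 13 methyl (1S,4aR,5S,8aS)-5-[(3E)-5-hydroxy-3-methylpent-3-en-1-yl]-1,4a-dimethyl-6-methylidenedecahydronaphthalene-1-carboxylate
Conditions: iBu2AlH (2.2 equiv), CH2Cl2, −78 °C; aq. potassium sodium tartrate; chromatography (minor Z isomer removed)
Reagents that add atoms: none
Why: chemoselective 1,2-reduction: the unhindered conjugated ethyl ester is reduced to the allylic alcohol at −78 °C while the methyl ester on the quaternary, neopentyl-like C-1 reacts far more slowly with the bulky hydride.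

Step 9
Reactants: 13 methyl (1S,4aR,5S,8aS)-5-[(3E)-5-hydroxy-3-methylpent-3-en-1-yl]-1,4a-dimethyl-6-methylidenedecahydronaphthalene-1-carboxylate
Product: 14 methyl (1S,4aR,5S,8aS)-5-{2-[(2R,3R)-3-(hydroxymethyl)-2-methyloxiran-2-yl]ethyl}-1,4a-dimethyl-6-methylidenedecahydronaphthalene-1-carboxylate
Conditions: Ti(OiPr)4 (10 mol %), D-(−)-diisopropyl tartrate (12 mol %), tBuOOH (2 equiv, decane solution), 4 Å molecular sieves, CH2Cl2, −20 °C
Reagents that add atoms: tert-butyl hydroperoxide CC(C)(C)OO
Why: Sharpless asymmetric epoxidation forms both C–O bonds of the oxirane only at the allylic alcohol double bond, and with D-(−)-tartrate an (E)-3-methylalk-2-en-1-ol gives the (2R,3R)-epoxy alcohol (the enantiomeric tartrate gives 2S,3S with geraniol), so both new stereocentres are set by the reagent while the exocyclic alkene and the ester are left alone.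

**Compound list**
1 | methyl 3-oxocyclohex-1-ene-1-carboxylate | COC(=O)C1=CC(=O)CCC1 | starting material
2 | but-3-en-2-one (methyl vinyl ketone) | CC(=O)C=C | starting material
3 | methyl (1S)-3-{[diethoxy(methyl)silyl]oxy}cyclohex-2-ene-1-carboxylate | COC(=O)[C@H]1CCCC(O[Si](C)(OCC)OCC)=C1 | intermediate
4 | methyl (1S,2R)-3-oxo-2-(3-oxobutyl)cyclohexane-1-carboxylate (ester and side chain trans) | COC(=O)[C@H]1CCCC(=O)[C@@H]1CCC(C)=O | intermediate
5 | methyl (1S,8aR)-6-oxo-1,2,3,4,6,7,8,8a-octahydronaphthalene-1-carboxylate (ester cis to H-8a) | COC(=O)[C@H]1CCCC2=CC(=O)CC[C@H]12 | intermediate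
6 | lithium (1S,4aS,8aR)-1-(methoxycarbonyl)-4a-methyl-1,2,3,4,4a,7,8,8a-octahydronaphthalen-6-olate (cis-fused) | COC(=O)[C@H]1CCC[C@]2(C)C=C([O-])CC[C@H]12.[Li+] | intermediate
7 | methyl (1S,4aS,8aR)-4a-methyl-6-{[(trifluoromethyl)sulfonyl]oxy}-1,2,3,4,4a,7,8,8a-octahydronaphthalene-1-carboxylate (cis-fused; ester, H-8a and 4a-methyl on one face) | COC(=O)[C@H]1CCC[C@]2(C)C=C(OS(=O)(=O)C(F)(F)F)CC[C@H]12 | intermediate
8 | methyl (1S,4aS,8aR)-4a-methyl-6-[(trimethylsilyl)methyl]-1,2,3,4,4a,7,8,8a-octahydronaphthalene-1-carboxylate | COC(=O)[C@H]1CCC[C@]2(C)C=C(C[Si](C)(C)C)CC[C@H]12 | intermediate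
9 | lithium ester enolate of 8 (C-1 planar; C-4a and C-8a as in 8) | COC([O-])=C1CCC[C@]2(C)C=C(C[Si](C)(C)C)CC[C@H]12.[Li+] | intermediate
10 | methyl (1S,4aR,8aS)-1,4a-dimethyl-6-[(trimethylsilyl)methyl]-1,2,3,4,4a,7,8,8a-octahydronaphthalene-1-carboxylate (ester, H-8a and 4a-methyl on one face) | COC(=O)[C@@]1(C)CCC[C@]2(C)C=C(C[Si](C)(C)C)CC[C@H]12 | intermediate
11 | methyl (1S,4aR,5S,8aS)-1,4a-dimethyl-6-methylidene-5-(3-oxobutyl)decahydronaphthalene-1-carboxylate | C=C1CC[C@H]2[C@](C)(CCC[C@]2(C)C(=O)OC)[C@H]1CCC(C)=O | intermediate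
12 | methyl (1S,4aR,5S,8aS)-5-[(3E)-5-ethoxy-3-methyl-5-oxopent-3-en-1-yl]-1,4a-dimethyl-6-methylidenedecahydronaphthalene-1-carboxylate | C=C1CC[C@H]2[C@](C)(CCC[C@]2(C)C(=O)OC)[C@H]1CC/C(C)=C/C(=O)OCC | intermediate
13 | methyl (1S,4aR,5S,8aS)-5-[(3E)-5-hydroxy-3-methylpent-3-en-1-yl]-1,4a-dimethyl-6-methylidenedecahydronaphthalene-1-carboxylate | C=C1CC[C@H]2[C@](C)(CCC[C@]2(C)C(=O)OC)[C@H]1CC/C(C)=C/CO | intermediate
14 | methyl (1S,4aR,5S,8aS)-5-{2-[(2R,3R)-3-(hydroxymethyl)-2-methyloxiran-2-yl]ethyl}-1,4a-dimethyl-6-methylidenedecahydronaphthalene-1-carboxylate | C=C1CC[C@H]2[C@](C)(CCC[C@]2(C)C(=O)OC)[C@H]1CC[C@@]1(C)O[C@@H]1CO | target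

**Count**
Total steps: 9. Longest linear sequence: 9 (1 → 14).

**Three steps most likely to fail**

Step 1 (the new tandem reaction: hydride regiochemistry, ee and the trapping are untested on this substrate). Fallback with known chemistry, from 1 back to 10: copper-catalysed asymmetric conjugate addition of Me2Zn to 1 (Cu(OTf)2 with a chiral sulfonate-bearing N-heterocyclic carbene ligand, a reaction known for cyclic γ-keto esters) puts the methyl on the ester-bearing carbon, and silylation of the zinc enolate with Me3SiOTf gives silyl enol ether F1. TiCl4-promoted Mukaiyama–Michael addition to 2 gives diketo ester F2. TsOH closes it to octalone F3, whose C-8a epimers are separated, the wrong one being re-equilibrated with DBU. Me2CuLi then PhNTf2 gives triflate F4, and Me3SiCH2MgCl with Pd(PPh3)4 gives 10. The quaternary centre is then set by the catalyst and step 5 is not needed; the price is weak control at C-8a next to a CH3/CO2Me quaternary carbon.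

Step 6 (bond formation next to a quaternary carbon; protodesilylation or attack on the wrong face are possible). Fallback from 5 back to 12, using enolate chemistry in place of the allylsilane: Me2CuLi then tBuMe2SiOTf gives silyl enol ether F5. LiN(iPr)2 and MeI give the C-1 methylated silyl enol ether F6. TiCl4-promoted Mukaiyama–Michael addition to 2 gives diketone F7, in which C-5 is α to a ketone and can be equilibrated with base if needed. The phosphonate anion of step 7 reacts only at the methyl ketone to give keto enoate F8. Zn/CH2Br2/TiCl4 methylenation of the ring ketone gives 12.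

Step 7 (E/Z ratio of a methyl ketone olefination; the Z isomer would give a diastereomeric epoxide). Fallback from 11 back to 12 with full E control: LiN(iPr)2 then ClP(O)(OEt)2 gives enol phosphate F9. Excess LiN(iPr)2 eliminates it to terminal alkyne F10. Me3Al with Cp2ZrCl2 (syn-carbometalation) gives (E)-alkenylalane F11, and ClCO2Et converts it into 12 as a single isomer.

Further compounds
F1 | step 1 | methyl (1S)-1-methyl-3-[(trimethylsilyl)oxy]cyclohex-2-ene-1-carboxylate | COC(=O)[C@@]1(C)CCCC(O[Si](C)(C)C)=C1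
F2 | step 1 | methyl (1S,2R)-1-methyl-3-oxo-2-(3-oxobutyl)cyclohexane-1-carboxylate | COC(=O)[C@@]1(C)CCCC(=O)[C@@H]1CCC(C)=O
F3 | step 1 | methyl (1S,8aS)-1-methyl-6-oxo-1,2,3,4,6,7,8,8a-octahydronaphthalene-1-carboxylate | COC(=O)[C@@]1(C)CCCC2=CC(=O)CC[C@H]12
F4 | step 1 | methyl (1S,4aS,8aS)-1,4a-dimethyl-6-{[(trifluoromethyl)sulfonyl]oxy}-1,2,3,4,4a,7,8,8a-octahydronaphthalene-1-carboxylate | COC(=O)[C@@]1(C)CCC[C@]2(C)C=C(OS(=O)(=O)C(F)(F)F)CC[C@H]12
F5 | step 6 | methyl (1S,4aS,8aR)-6-{[tert-butyl(dimethyl)silyl]oxy}-4a-methyl-1,2,3,4,4a,7,8,8a-octahydronaphthalene-1-carboxylate | COC(=O)[C@H]1CCC[C@]2(C)C=C(O[Si](C)(C)C(C)(C)C)CC[C@H]12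
F6 | step 6 | methyl (1S,4aS,8aS)-6-{[tert-butyl(dimethyl)silyl]oxy}-1,4a-dimethyl-1,2,3,4,4a,7,8,8a-octahydronaphthalene-1-carboxylate | COC(=O)[C@@]1(C)CCC[C@]2(C)C=C(O[Si](C)(C)C(C)(C)C)CC[C@H]12
F7 | step 6 | methyl (1S,4aS,5R,8aS)-1,4a-dimethyl-6-oxo-5-(3-oxobutyl)decahydronaphthalene-1-carboxylate | O=C1CC[C@H]2[C@](C)(CCC[C@]2(C)C(=O)OC)[C@H]1CCC(C)=O
F8 | step 6 | methyl (1S,4aS,5R,8aS)-5-[(3E)-5-ethoxy-3-methyl-5-oxopent-3-en-1-yl]-1,4a-dimethyl-6-oxodecahydronaphthalene-1-carboxylate | O=C1CC[C@H]2[C@](C)(CCC[C@]2(C)C(=O)OC)[C@H]1CC/C(C)=C/C(=O)OCC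
F9 | step 7 | methyl (1S,4aR,5S,8aS)-5-{3-[(diethoxyphosphoryl)oxy]but-3-en-1-yl}-1,4a-dimethyl-6-methylidenedecahydronaphthalene-1-carboxylate | C=C1CC[C@H]2[C@](C)(CCC[C@]2(C)C(=O)OC)[C@H]1CCC(=C)OP(=O)(OCC)OCC
F10 | step 7 | methyl (1S,4aR,5S,8aS)-5-(but-3-yn-1-yl)-1,4a-dimethyl-6-methylidenedecahydronaphthalene-1-carboxylate | C=C1CC[C@H]2[C@](C)(CCC[C@]2(C)C(=O)OC)[C@H]1CCC#C
F11 | step 7 | methyl (1S,4aR,5S,8aS)-5-[(3E)-4-(dimethylalumanyl)-3-methylbut-3-en-1-yl]-1,4a-dimethyl-6-methylidenedecahydronaphthalene-1-carboxylate | C=C1CC[C@H]2[C@](C)(CCC[C@]2(C)C(=O)OC)[C@H]1CC/C(C)=C/[Al](C)C
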